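**Retrosynthetic overview**

1. The target is reached from its hexabenzyl ether by hydrogenolysis; the 6,8''-biaryl bond and the whole flavone unit are in place before the stereocentre is made.
2. Key disconnection: ring C of the flavanone is cut at C2–C3 and at O1–C8a. This gives 4-(benzyloxy)benzaldehyde and the trimethylsilyl enol ether of a 2-fluoroaryl methyl ketone, joined forward by a catalytic asymmetric Mukaiyama aldol and a fluoride-relayed SNAr ring closure in one flask (a hetero-Diels–Alder reaction run in two stages).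
3. Enabling feature: ring A of the flavanone is a phloroglucinol ring, so C8a is ortho to C4a (which carries the C4 ketone) and meta to both O5 and O7. A fluorine on C8a is therefore activated by the ketone (C8a=C4a–C4=O, a vinylogous acyl fluoride) and not deactivated by the ether oxygens, while C3 is the α-carbon of the same ketone.
4. Biaryl bond: Suzuki–Miyaura coupling of an aryl iodide (from 5-fluororesorcinol by C-acetylation, iodination between the hydroxyls, benzylation) with a flavone-8-boronate (from apigenin by benzylation, C8 iodination, borylation).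
5. Ring order: the three rings of the flavone and ring A of the flavanone are bought in; the biaryl bond follows; ring C of the flavanone is the last ring formed, together with the attachment of ring B and the setting of C2.

Key step: step 9

Remark on the chemistry: the target SMILES fixes only C2 (S) and leaves the hindered 6,8''-biaryl axis open, so the axis is not controlled and any rotamer mixture about it is accepted; the hand of the aldol catalyst is taken as the one that adds to the Si face of the aldehyde, which is what (2S) requires.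

**Route**

Step 1
Reactants: 1 5-fluorobenzene-1,3-diol (5-fluororesorcinol)
Product: 2 1-(2-fluoro-4,6-dihydroxyphenyl)ethan-1-one
Conditions: AcOH, BF3·OEt2, 90 °C; then aq. NaOAc
Reagents that add atoms: acetic acid CC(=O)O
Why: BF3-promoted Friedel–Crafts C-acylation of a resorcinol takes place at C4 (ortho to one hydroxyl and para to the other), as in the standard preparation of 2,4-dihydroxyacetophenone, and the chelated boron complex of the product resists a second acylation.

Step 2
Reactants: 2 1-(2-fluoro-4,6-dihydroxyphenyl)ethan-1-one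
Product: 3 1-(6-fluoro-2,4-dihydroxy-3-iodophenyl)ethan-1-one
Conditions: I2 (0.4 equiv), HIO3 (0.2 equiv), EtOH/H2O, 35 °C
Reagents that add atoms: iodine II; iodic acid O[I](=O)=O
Why: Electrophilic aromatic iodination of a chelated 2,4-dihydroxyaryl ketone with I2/HIO3 goes to the carbon between the two hydroxyls (bond fixation by the hydrogen-bonded ketone), and here that carbon is also para to fluorine whereas the only other free position is ortho to it.

Step 3
Reactants: 3 1-(6-fluoro-2,4-dihydroxy-3-iodophenyl)ethan-1-one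
Product: 4 1-[2,4-bis(benzyloxy)-6-fluoro-3-iodophenyl]ethan-1-one
Conditions: BnBr, K2CO3, DMF, 60 °C
Reagents that add atoms: benzyl bromide BrCc1ccccc1
Why: Williamson ether synthesis on both phenols; the warm DMF/K2CO3 conditions are needed for the hydrogen-bonded, iodine-flanked hydroxyl, and the C–F bond is safe because the ring is an electron-rich phenoxide while the reaction runs.

Step 4
Reactants: 5 apigenin (5,7-dihydroxy-2-(4-hydroxyphenyl)-4H-chromen-4-one)
Product: 6 5,7-bis(benzyloxy)-2-[4-(benzyloxy)phenyl]-4H-chromen-4-one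
Conditions: BnBr (excess), K2CO3, DMF, 80 °C
Reagents that add atoms: benzyl bromide BrCc1ccccc1
Why: Williamson ether synthesis; the 7- and 4'-hydroxyls react first and the hydrogen-bonded 5-hydroxyl follows with excess reagent and heat.

Step 5
Reactants: 6 5,7-bis(benzyloxy)-2-[4-(benzyloxy)phenyl]-4H-chromen-4-one
Product: 7 5,7-bis(benzyloxy)-2-[4-(benzyloxy)phenyl]-8-iodo-4H-chromen-4-one
Conditions: I2, AgOCOCF3, CH2Cl2, 0 °C to rt, dark
Reagents that add atoms: iodine II
Why: Silver-assisted electrophilic iodination of a fully O-alkylated 5,7-dioxygenated flavone is known to go to C8 of ring A, which is activated by O7, O5 and O1 and is less crowded than C6 between two benzyloxy groups, while ring B is deactivated by conjugation with the pyranone.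

Step 6
Reactants: 7 5,7-bis(benzyloxy)-2-[4-(benzyloxy)phenyl]-8-iodo-4H-chromen-4-one
Product: 8 5,7-bis(benzyloxy)-2-[4-(benzyloxy)phenyl]-8-(4,4,5,5-tetramethyl-1,3,2-dioxaborolan-2-yl)-4H-chromen-4-one
Conditions: B2pin2, PdCl2(dppf) (cat.), KOAc, 1,4-dioxane, 90 °C
Reagents that add atoms: bis(pinacolato)diboron CC1(C)OB(OC1(C)C)B1OC(C)(C)C(C)(C)O1
Why: Miyaura borylation of the aryl iodide with PdCl2(dppf) and the weak base KOAc, which leaves the flavone and the benzyl ethers untouched.

Step 7
Reactants: 4 1-[2,4-bis(benzyloxy)-6-fluoro-3-iodophenyl]ethan-1-one; 8 the flavone-8-boronic acid pinacol ester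
Product: 9 8-[3-acetyl-2,6-bis(benzyloxy)-4-fluorophenyl]-5,7-bis(benzyloxy)-2-[4-(benzyloxy)phenyl]-4H-chromen-4-one (racemic about the biaryl axis)
Conditions: Pd(OAc)2 (cat.), SPhos, K3PO4, toluene/H2O, 90 °C
Reagents that add atoms: none
Why: Suzuki–Miyaura coupling with a dialkylbiarylphosphine ligand suited to di-ortho-substituted partners on both sides; the C–I bond reacts while the C–F bond and the methyl ketone stay, and the new tetra-ortho-substituted axis forms without control.

Step 8
Reactants: 9 the biaryl methyl ketone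
Product: 10 5,7-bis(benzyloxy)-8-{2,6-bis(benzyloxy)-4-fluoro-3-[1-(trimethylsilyloxy)ethenyl]phenyl}-2-[4-(benzyloxy)phenyl]-4H-chromen-4-one (trimethylsilyl enol ether of 9)
Conditions: TMSOTf, Et3N, CH2Cl2, 0 °C; cold aq. NaHCO3 wash; used crude
Reagents that add atoms: trimethylsilyl trifluoromethanesulfonate C[Si](C)(C)OS(=O)(=O)C(F)(F)F
Why: Soft enolisation (silyl triflate/amine) of the only enolisable carbonyl, the methyl ketone, gives the terminal enol silane; the flavone carbonyl has no saturated α-carbon that could follow this path.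

Step 9
Reactants: 10 the trimethylsilyl enol ether; 11 4-(benzyloxy)benzaldehyde
Product: 14 (2S)-5,7-bis(benzyloxy)-6-{5,7-bis(benzyloxy)-2-[4-(benzyloxy)phenyl]-4-oxo-4H-chromen-8-yl}-2-[4-(benzyloxy)phenyl]-2,3-dihydro-4H-chromen-4-one (hexabenzyl ether of the target), via silyl aldolate 12 (not isolated), via tetrabutylammonium alkoxide 13 (not isolated)
Conditions: (i) 11 (1.5 equiv), Si-face-selective antipode of 2-butyl-4-(indol-3-ylmethyl)-3-tosyl-1,3,2-oxazaborolidin-5-one (0.2 equiv), EtCN, –78 °C; (ii) Bu4N[Ph3SiF2] (0.5 equiv), –78 to –30 °C; then AcOH, –30 °C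
Reagents that add atoms: none
Why: Proposed new method: the enol silane 10 is the benzo-fused counterpart of 1-methoxy-3-silyloxybutadiene (C3=C4(OSiMe3)–C4a=C8a–F), and its union with aldehyde 11 is run as a hetero-Diels–Alder reaction in two stages: a chiral-boron-catalysed Mukaiyama aldol makes C3–C2 and gives silyl aldolate 12, then fluoride frees alkoxide 13, whose oxygen adds to C8a and expels fluoride (SNAr), and the expelled fluoride desilylates the next molecule of 12, so that the ring closure runs as a chain with Me3SiF as the only by-product. The closest known reaction is the oxazaborolidinone-catalysed Mukaiyama aldol/dihydropyranone annulation of silyloxydienes with aldehydes, joined here to the known fluoride-mediated O-arylation of silyl ethers by ketone-activated aryl fluorides. The pyranone ring closes by 6-endo-trig addition–elimination at C8a, in which C8a=C4a–C4=O acts as a vinylogous acyl fluoride. C2 is set under catalyst control in the aldol (Si-face attack on 11) and is not a reacting centre in the ring closure, so it should be carried over unchanged. The step needs enantioface selectivity, ring closure faster than retro-aldol cleavage or β-elimination of 13, and no base-induced ring opening of 14; the ortho ketone and the meta position of the C8a–F bond to both benzyloxy groups keep the SNAr fast, the absence of a free ortho phenol excludes an oxa-Michael route through a chalcone, and the low temperature, the substoichiometric fluoride and the cold acetic acid quench limit the exposure of 13 and 14 to base.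

Step 10
Reactants: 14 the hexabenzyl ether of the target
Product: 15 (2S)-5,7-dihydroxy-6-[5,7-dihydroxy-2-(4-hydroxyphenyl)-4-oxo-4H-chromen-8-yl]-2-(4-hydroxyphenyl)-2,3-dihydro-4H-chromen-4-one (target)
Conditions: H2 (1 atm), 10% Pd/C, THF/MeOH, rt
Reagents that add atoms: none
Why: Hydrogenolysis of the six aryl benzyl ethers under neutral conditions, which cannot epimerise C2; the flavone C2=C3 bond and the two aryl ketones are reduced much more slowly and the reaction is stopped after the uptake of six equivalents of H2.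

**Compound list**

1 | 5-fluorobenzene-1,3-diol | Oc1cc(O)cc(F)c1 | starting material
2 | 1-(2-fluoro-4,6-dihydroxyphenyl)ethan-1-one | CC(=O)c1c(O)cc(O)cc1F | intermediate
3 | 1-(6-fluoro-2,4-dihydroxy-3-iodophenyl)ethan-1-one | CC(=O)c1c(O)c(I)c(O)cc1F | intermediate
4 | 1-[2,4-bis(benzyloxy)-6-fluoro-3-iodophenyl]ethan-1-one | CC(=O)c1c(OCc2ccccc2)c(I)c(OCc2ccccc2)cc1F | intermediate
5 | apigenin | O=c1cc(-c2ccc(O)cc2)oc2cc(O)cc(O)c12 | starting material
6 | 5,7-bis(benzyloxy)-2-[4-(benzyloxy)phenyl]-4H-chromen-4-one | O=c1cc(-c2ccc(OCc3ccccc3)cc2)oc2cc(OCc3ccccc3)cc(OCc3ccccc3)c12 | intermediate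
7 | 5,7-bis(benzyloxy)-2-[4-(benzyloxy)phenyl]-8-iodo-4H-chromen-4-one | O=c1cc(-c2ccc(OCc3ccccc3)cc2)oc2c(I)c(OCc3ccccc3)cc(OCc3ccccc3)c12 | intermediate
8 | 5,7-bis(benzyloxy)-2-[4-(benzyloxy)phenyl]-8-(4,4,5,5-tetramethyl-1,3,2-dioxaborolan-2-yl)-4H-chromen-4-one | O=c1cc(-c2ccc(OCc3ccccc3)cc2)oc2c(B3OC(C)(C)C(C)(C)O3)c(OCc3ccccc3)cc(OCc3ccccc3)c12 | intermediate
9 | 8-[3-acetyl-2,6-bis(benzyloxy)-4-fluorophenyl]-5,7-bis(benzyloxy)-2-[4-(benzyloxy)phenyl]-4H-chromen-4-one (axis not controlled) | CC(=O)c1c(OCc2ccccc2)c(-c2c(OCc3ccccc3)cc(OCc3ccccc3)c3c(=O)cc(-c4ccc(OCc5ccccc5)cc4)oc23)c(OCc2ccccc2)cc1F | intermediate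
10 | trimethylsilyl enol ether of 9 | C=C(O[Si](C)(C)C)c1c(OCc2ccccc2)c(-c2c(OCc3ccccc3)cc(OCc3ccccc3)c3c(=O)cc(-c4ccc(OCc5ccccc5)cc4)oc23)c(OCc2ccccc2)cc1F | intermediate
11 | 4-(benzyloxy)benzaldehyde | O=Cc1ccc(OCc2ccccc2)cc1 | starting material
12 | (S)-β-trimethylsilyloxy ketone (silyl aldolate), not isolated | O=C(C[C@@H](c1ccc(OCc2ccccc2)cc1)O[Si](C)(C)C)c1c(OCc2ccccc2)c(-c2c(OCc3ccccc3)cc(OCc3ccccc3)c3c(=O)cc(-c4ccc(OCc5ccccc5)cc4)oc23)c(OCc2ccccc2)cc1F | intermediate
13 | tetrabutylammonium (S)-alkoxide of the aldol, not isolated | O=C(C[C@@H](c1ccc(OCc2ccccc2)cc1)[O-])c1c(OCc2ccccc2)c(-c2c(OCc3ccccc3)cc(OCc3ccccc3)c3c(=O)cc(-c4ccc(OCc5ccccc5)cc4)oc23)c(OCc2ccccc2)cc1F.CCCC[N+](CCCC)(CCCC)CCCC | intermediate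
14 | (2S)-5,7-bis(benzyloxy)-6-{5,7-bis(benzyloxy)-2-[4-(benzyloxy)phenyl]-4-oxo-4H-chromen-8-yl}-2-[4-(benzyloxy)phenyl]-2,3-dihydro-4H-chromen-4-one | O=C1C[C@@H](c2ccc(OCc3ccccc3)cc2)Oc2cc(OCc3ccccc3)c(-c3c(OCc4ccccc4)cc(OCc4ccccc4)c4c(=O)cc(-c5ccc(OCc6ccccc6)cc5)oc34)c(OCc3ccccc3)c21 | intermediate
15 | (2S)-5,7-dihydroxy-6-[5,7-dihydroxy-2-(4-hydroxyphenyl)-4-oxo-4H-chromen-8-yl]-2-(4-hydroxyphenyl)-2,3-dihydro-4H-chromen-4-one | O=C1C[C@@H](c2ccc(O)cc2)Oc2cc(O)c(-c3c(O)cc(O)c4c(=O)cc(-c5ccc(O)cc5)oc34)c(O)c21 | target

**Step count and risks**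

Total steps: 10. Longest linear sequence: 7 steps (steps 4–10, or steps 1–3 followed by 7–10).

Steps most likely to fail:

1. Step 9. The free alkoxide may revert by retro-aldol cleavage and re-add without control before the ring closes (erosion of the C2 configuration), it may eliminate to the chalcone, the product may ring-open under the basic fluoride, or the basic flavone carbonyl may slow the boron catalyst; any enol silane left when fluoride is added would also give an uncatalysed aldol. The fallback builds ring C by known chemistry and puts ring B on last. It sets out from 9: formylation of the methyl ketone with ethyl formate and NaH in THF, then warming in DMF, should let the enolate oxygen displace the ortho fluorine and give 5,7-bis(benzyloxy)-6-{5,7-bis(benzyloxy)-2-[4-(benzyloxy)phenyl]-4-oxo-4H-chromen-8-yl}-4H-chromen-4-one F1. Asymmetric conjugate addition of [4-(benzyloxy)phenyl]boronic acid to F1 with Pd(OCOCF3)2, a tert-butyl pyridine-oxazoline ligand (antipode for the (2S) series), NH4PF6 and H2O in ClCH2CH2Cl at 60 °C should then give 14, where the route is rejoined. The flavone unit carries an aryl group on its β-carbon and should not compete.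

2. Step 7. Protodeboronation of the boronate flanked by two oxygen substituents under aqueous base, and slow coupling at the fourfold ortho-substituted axis, may stall the reaction. The fallback is a base-free Negishi coupling that sets out from 7: Zn dust and LiCl in THF at 50 °C should insert into the C–I bond and give {5,7-bis(benzyloxy)-2-[4-(benzyloxy)phenyl]-4-oxo-4H-chromen-8-yl}zinc iodide F2, which is coupled with 4 using Pd2(dba)3 and SPhos in THF at 60 °C to come back to the route at 9.

3. Step 2. Iodination may also take place at the position between fluorine and hydroxyl, or twice. The fallback puts the iodine in first, where the site is not in doubt, and sets out from 1: I2 and NaHCO3 in water at 0 °C should iodinate between the two hydroxyls to give 5-fluoro-2-iodobenzene-1,3-diol F3; BnBr and K2CO3 in DMF give 1,3-bis(benzyloxy)-5-fluoro-2-iodobenzene F4, whose two free positions are equivalent; Vilsmeier–Haack formylation (POCl3, DMF, 70 °C) gives 2,4-bis(benzyloxy)-6-fluoro-3-iodobenzaldehyde F5; MeMgBr in THF at –78 °C gives racemic 1-[2,4-bis(benzyloxy)-6-fluoro-3-iodophenyl]ethan-1-ol F6; oxidation with 1,1,1-triacetoxy-1,1-dihydro-1,2-benziodoxol-3(1H)-one in CH2Cl2 gives 4, where the route is rejoined.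

**Further compounds**

F1 | step 9 | 5,7-bis(benzyloxy)-6-{5,7-bis(benzyloxy)-2-[4-(benzyloxy)phenyl]-4-oxo-4H-chromen-8-yl}-4H-chromen-4-one | O=c1ccoc2cc(OCc3ccccc3)c(-c3c(OCc4ccccc4)cc(OCc4ccccc4)c4c(=O)cc(-c5ccc(OCc6ccccc6)cc5)oc34)c(OCc3ccccc3)c12
F2 | step 7 | {5,7-bis(benzyloxy)-2-[4-(benzyloxy)phenyl]-4-oxo-4H-chromen-8-yl}zinc iodide | O=c1cc(-c2ccc(OCc3ccccc3)cc2)oc2c([Zn]I)c(OCc3ccccc3)cc(OCc3ccccc3)c12
F3 | step 2 | 5-fluoro-2-iodobenzene-1,3-diol | Oc1cc(F)cc(O)c1I
F4 | step 2 | 1,3-bis(benzyloxy)-5-fluoro-2-iodobenzene | Fc1cc(OCc2ccccc2)c(I)c(OCc2ccccc2)c1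
F5 | step 2 | 2,4-bis(benzyloxy)-6-fluoro-3-iodobenzaldehyde | O=Cc1c(OCc2ccccc2)c(I)c(OCc2ccccc2)cc1F
F6 | step 2 | 1-[2,4-bis(benzyloxy)-6-fluoro-3-iodophenyl]ethan-1-ol (racemic) | CC(O)c1c(OCc2ccccc2)c(I)c(OCc2ccccc2)cc1F
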